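The readings are calculated on assumed constants; scatter was added.

- We back dusk, and we size that choice with one number that holds no clock.

| flask | G | E | X | remark | time |
|---|---|---|---|---|---|
| green | 0.20 M | 1.5 equiv | 0.2 mol% | run made earlier |  |
| ochre | 0.10 M | 1.5 equiv | 0.2 mol% | run made earlier |  |
| red | 0.40 M | 1.5 equiv | 0.2 mol% | run made earlier |  |
| grey | 0.20 M | 1.5 equiv | 0.1 mol% | run made earlier |  |
| summer | 0.20 M | 1.50 equiv | 0.2 mol% | a closed flask charged with all of it at once and left for 10 min | 10 min |
| winter | 0.20 M (fed, over 8.00 min) | 1.50 equiv | 0.2 mol% | all but G at the start; G goes in evenly over 8.00 min, the run ends at 10 min | 10 min |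
| dusk | 0.20 M | 1.50 equiv (fed, over 8.00 min) | 0.2 mol% | all but E at the start; E goes in evenly over 8.00 min, the run ends at 10 min | 10 min |
| autumn | 0.20 M | 1.50 equiv | 0.2 mol% | one stirred flow tank at steady state, fed with the mixture as stated, mean residence time 10 min |  |

| green: time / min | green: L / % | ochre: time / min | ochre: L / % | red: time / min | red: L / % | grey: time / min | grey: L / % |
|---|---|---|---|---|---|---|---|
| 0.833 | 47.3 | 1.00 | 39.7 | 2.50 | 32.0 | 1.00 | 53.3 |
| 1.50 | 43.4 | 3.00 | 37.1 | 5.00 | 25.8 | 2.00 | 49.3 |
| 3.00 | 36.6 | 6.00 | 32.4 | 8.00 | 21.5 | 3.00 | 46.5 |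
| 5.00 | 31.5 | 8.00 | 30.0 | 10.0 | 20.8 | 6.00 | 40.9 |
| 10.0 | 27.3 | 12.0 | 26.4 | 12.0 | 21.6 | 12.0 | 36.4 |

(scatter of a reading: 0.5 percentage points)

- the stated concentrations are those of everything mixed, before any reaction; amounts are the same in each set-up
- the analysis behind the earlier runs scatters by 0.5 percentage points, standard deviation
- the feed brings no volume worth counting
- the earlier runs were made in a closed, stirred flask

- the set-up with the highest amount of L at the outlet or at the end, in percent of the G put in ("none" if the first two lie within 2 percentage points) (summer / winter / dusk / autumn / none)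
- amount of L at the outlet or at the end, in percent of the G put in, summer
- amount of L at the outlet or at the end, in percent of the G put in, winter
- amount of L at the outlet or at the end, in percent of the G put in, dusk
- amount of L at the outlet or at the end, in percent of the G put in, autumn

- Divide the rate that makes L by the rate that returns it and time drops out. At balance, L over free G times free E times the G concentration stays fixed, with L, G and E as fractions of the G charged; this is the equilibrium constant.
- If L alone has formed, grey's first reading gives 5.90 M⁻¹ and ochre's gives 5.97 M⁻¹. These two ways agree from different concentrations, so we carry 5.94 M⁻¹ as the balance number, L over free G, free E and G concentration.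
- Green's first reading gives 4.37 M⁻¹ and red's 0.997 M⁻¹, both lower. These are the ones that cheat: each had more X concentration times minutes than grey, and L already lost is wrongly counted as free G and E. Any such loss pulls the number down, so ours is a floor.
- Our own reckoning assumes that dusk loses little L. At the G charge the balance number then gives 53.4 % of L.
- The forecast differs: it also picks dusk, saying “E stays scarce while G is present, which protects L”, but puts dusk at 42 %, within 30 % to 54 %. It gives summer 27.2 %, winter 25 % and autumn 32 %.
- The flask gives summer 27.4 %, winter 27.8 %, dusk 54.8 % and autumn 29.1 %, so dusk comes first.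

    L + X ⇌ D + X, rate k1*[X]*[L] forward; the back reaction follows from the equilibrium constant (k = 42.0 M⁻¹ s⁻¹)
    G + E ⇌ D (K = 79.0 M⁻¹, k = 0.00830 M⁻¹ s⁻¹)
    G + X → Z (k = 0.180 M⁻¹ s⁻¹)
    G + E ⇌ L (K = 13.0 M⁻¹, k = 0.160 M⁻¹ s⁻¹)

- Dusk ended with G at 27 % of the G charged and E at 51 % of its own charge, which put the number at 13.5 M⁻¹, above our floor and close to 13 M⁻¹. The neighbouring dusk flask with 0.080 M of G keeps the recipe otherwise. Its simulated G and E give 13.3 M⁻¹, our carried floor reckons 35.3 % of L, and the flask ends at 41.8 %.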